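**Plan**

- Numbering used below: lactone O5–C1(=O)–C2(Me)–C3(OAc)–C4(Me)–C5; tetrahydropyran O4–C4–C5–C6(Me)–C7(O-acyl)–C8(Me); C4–C5 is the ring fusion.
- Enabling feature: in the pyran ring C4 carries an acyl carbon (C3, acceptor), C7 carries oxygen (donor), and the two are tied by C8–O4. C4/C7 are therefore a masked 1,4-dipole that can be stored as the C4–C7 bond of a 3-silyloxyoxetane-2-carboxylate, and C5–C6 is a propanal enol silane.
- Cuts: side-chain alkene and O7–acyl ester; lactone C1–O5 and C2–C3; then C6–C7 and C4–C5 of the pyran in one operation (formal [4+2] of oxetane 6 with enol silane 8). The oxetane is a temporary ring traced back to (S)-but-3-yn-2-ol.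
- Forward: oxetane (steps 1–5), pyran ring with the C4–C7 stereocentres (step 7), lactone ring by anti-aldol and acyl transfer (steps 8–10), then acetate, O7 release, phosphonoacetate and Z-olefination (steps 11–16).
- Stereochemistry: C8 from (S)-but-3-yn-2-ol; C4, C5, C6, C7 from the key step under control of C8 (all-equatorial chair, axial C4 methyl); C2 and C3 from the oxazolidinone-controlled anti-aldol, matched with chelation by O4; Z-alkene from the Still–Gennari olefination.

Key step: step 7

Remark: compounds 3–6 are carried as mixtures at the oxetane carbons other than the methyl-bearing carbinol carbon (left undefined in the SMILES), because both become trigonal in step 7.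

**Step 1**
Reactants: 1 (S)-but-3-yn-2-ol
Product: 2 methyl (S)-4-hydroxypent-2-ynoate
Conditions: n-BuLi (2.05 equiv), THF, −78 °C; ClCO2Me (1.0 equiv), −78 °C; aq. NH4Cl
Reagents that add atoms: methyl chloroformate, COC(=O)Cl
Why: C-acylation of the dilithio alkoxide–acetylide, whose acetylide carbon is the more nucleophilic site at −78 °C; the carbinol stereocentre is not touched.

**Step 2**
Reactants: 2 methyl (S)-4-hydroxypent-2-ynoate
Product: 3 methyl (4S)-4-methyl-3-oxooxetane-2-carboxylate
Conditions: IPrAuNTf2 (5 mol %), 4-acetylpyridine N-oxide (2 equiv), ClCH2CH2Cl, 60 °C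
Reagents that add atoms: 4-acetylpyridine N-oxide, CC(=O)c1cc[n+]([O-])cc1
Why: Gold-catalysed oxidative cyclisation of a propargylic alcohol to an oxetan-3-one: the N-oxide adds to the β-carbon of the gold-activated ynoate, and the α-oxo gold carbene at the ester-bearing carbon inserts into the O–H bond, leaving the carbinol centre intact.

**Step 3**
Reactants: 3 methyl (4S)-4-methyl-3-oxooxetane-2-carboxylate
Product: 4 methyl (4S)-2,4-dimethyl-3-oxooxetane-2-carboxylate
Conditions: MeI, K2CO3, acetone, 0 °C to rt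
Reagents that add atoms: iodomethane, CI
Why: C-alkylation of a β-keto ester enolate, only the doubly activated C–H being removed by carbonate; the configuration of the new quaternary carbon is irrelevant because it is erased in step 7.

**Step 4**
Reactants: 4 methyl (4S)-2,4-dimethyl-3-oxooxetane-2-carboxylate
Product: 5 methyl (4S)-3-hydroxy-2,4-dimethyloxetane-2-carboxylate
Conditions: NaBH4, CeCl3·7H2O, MeOH, −78 °C; AcOH quench
Reagents that add atoms: none
Why: Luche reduction at low temperature with an acidic quench reduces the ketone without a free alkoxide that could trigger retro-Claisen or retro-aldol opening; the new carbinol configuration is erased in step 7.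

**Step 5**
Reactants: 5 methyl (4S)-3-hydroxy-2,4-dimethyloxetane-2-carboxylate
Product: 6 methyl (4S)-3-[(tert-butyldimethylsilyl)oxy]-2,4-dimethyloxetane-2-carboxylate
Conditions: TBSOTf, 2,6-lutidine, CH2Cl2, −78 °C
Reagents that add atoms: tert-butyldimethylsilyl trifluoromethanesulfonate, CC(C)(C)[Si](C)(C)OS(=O)(=O)C(F)(F)F
Why: Silylation of a secondary alcohol under a non-nucleophilic base never forms the alkoxide, so the strained aldol does not open, and it installs the silyloxy donor next to the ester acceptor.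

**Step 6**
Reactants: 7 allyloxytrimethylsilane
Product: 8 (E)-trimethyl(prop-1-en-1-yloxy)silane
Conditions: [Ir(cod)(PMePh2)2]PF6 (1 mol %, pre-activated with H2), THF, rt
Reagents that add atoms: none
Why: Iridium hydride-catalysed 1,3-hydrogen shift (allyl ether to enol ether isomerisation), which gives the (E)-enol silane selectively.

**Step 7**
Reactants: 6 methyl (4S)-3-[(tert-butyldimethylsilyl)oxy]-2,4-dimethyloxetane-2-carboxylate; 8 (E)-trimethyl(prop-1-en-1-yloxy)silane
Product: 11 methyl (2S,3S,4R,5R,6S)-5-[(tert-butyldimethylsilyl)oxy]-2,4,6-trimethyl-3-[(trimethylsilyl)oxy]oxane-2-carboxylate, via oxocarbenium enolate zwitterion 9 (not isolated), via open-chain silyloxocarbenium enolate 10 (not isolated)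
Conditions: Sc(OTf)3 (10 mol %), 8 (3 equiv), 2,6-di-tert-butylpyridine (20 mol %), 4 Å molecular sieves, CH2Cl2, −40 to 0 °C; aq. NaHCO3
Reagents that add atoms: none
Why: Proposed new method: Sc(OTf)3 binds the α-alkoxy ester of 6 as a chelate (ester carbonyl and ring oxygen) and, pushed by the silyloxy donor, the strained donor–acceptor C–C bond of the oxetane (C4–C7) breaks heterolytically to zwitterion 9 (silyl oxocarbenium at C7, chelated glycolate-type enolate at C4, held together by C8–O4); the β-carbon (C6) of enol silane 8 adds to C7 to give 10, whose new silyl oxocarbenium (C5) is captured by the enolate carbon C4. The closest known reaction types are the Lewis-acid formal [4+2] cycloaddition of donor–acceptor cyclobutanes (alkoxycyclobutane diesters, 3-alkoxycyclobutanones) with aldehydes and enol silanes, and the ring opening of 2-siloxycyclopropanecarboxylates. Only the tetrahydropyran ring is closed, by a 6-(enolexo)-exo-trig Mukaiyama-type aldol attack of C4 on C5 that follows the intermolecular Mukaiyama-type C6–C7 bond formation. C7 is set relative to C8 by attack anti to the C8–O4 bond (polar Felkin–Anh sense, 7,8-anti); C6 and C5 follow from the (E)-enol silane adding through a chair-like array in which C6–Me and C5–OSiMe3 are equatorial; C4 is set in the same chair because the bulkier enolate terminus (C3) takes the equatorial and the methyl the axial position. The step needs C–C instead of C–O cleavage of the oxetane, which the vicinal donor/acceptor pair and the bidentate binding of the Lewis acid should secure, and it needs the reactive termini not to react with other substrate molecules, which is secured because nucleophile and electrophile exist only as the transient zwitterion that re-closes unless trapped by the excess enol silane.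

**Step 8**
Reactants: 11 methyl (2S,3S,4R,5R,6S)-5-[(tert-butyldimethylsilyl)oxy]-2,4,6-trimethyl-3-[(trimethylsilyl)oxy]oxane-2-carboxylate
Product: 12 (2S,3S,4R,5R,6S)-5-[(tert-butyldimethylsilyl)oxy]-2,4,6-trimethyl-3-[(trimethylsilyl)oxy]oxane-2-carbaldehyde
Conditions: i-Bu2AlH (DIBAL-H), CH2Cl2, −78 °C; aq. KNaC4H4O6
Reagents that add atoms: none
Why: Partial reduction of an α-alkoxy ester: the tetrahedral aluminium hemiacetal, chelated by the ring oxygen, should persist at −78 °C and collapse to the aldehyde only on work-up.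

**Step 9**
Reactants: 12 (2S,3S,4R,5R,6S)-5-[(tert-butyldimethylsilyl)oxy]-2,4,6-trimethyl-3-[(trimethylsilyl)oxy]oxane-2-carbaldehyde; 13 (4S)-4-benzyl-3-propanoyl-1,3-oxazolidin-2-one
Product: 14 (4S)-4-benzyl-3-[(2R,3S)-3-{(2S,3S,4R,5R,6S)-5-[(tert-butyldimethylsilyl)oxy]-2,4,6-trimethyl-3-[(trimethylsilyl)oxy]oxan-2-yl}-2-methyl-3-[(trimethylsilyl)oxy]propanoyl]-1,3-oxazolidin-2-one
Conditions: MgCl2 (20 mol %), Et3N, Me3SiCl, EtOAc, rt
Reagents that add atoms: chlorotrimethylsilane, C[Si](C)(C)Cl
Why: Evans MgCl2-catalysed anti-aldol of a non-enolisable aldehyde: the chelated (Z)-magnesium enolate reacts on the face away from the benzyl group (sets C2, as in alkylations of the same enolate) with anti topicity (sets C3), the C3 configuration also expected for attack on the O4-chelated aldehyde from the side of the axial C4 methyl, so reagent and substrate control should be matched, and in situ silylation turns the catalyst over.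

**Step 10**
Reactants: 14 (the anti-aldol adduct of step 9)
Product: 16 (3R,4S,4aR,6S,7R,8S,8aS)-7-[(tert-butyldimethylsilyl)oxy]-4-hydroxy-3,4a,6,8-tetramethylhexahydropyrano[3,2-b]pyran-2(3H)-one, via diol imide 15 (not isolated)
Conditions: citric acid, MeOH, 0 °C; then Et3N, DMAP (cat.), toluene, 60 °C
Reagents that add atoms: none
Why: Mild acid methanolysis removes both trimethylsilyl ethers while the TBS ether stays, and the freed C5 hydroxyl then attacks the imide carbonyl (6-exo-trig intramolecular acyl transfer) to close the trans-fused δ-lactone and release the auxiliary without touching a stereocentre.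

**Step 11**
Reactants: 16 (the hydroxy lactone of step 10)
Product: 17 (3R,4S,4aS,6S,7R,8S,8aS)-7-[(tert-butyldimethylsilyl)oxy]-3,4a,6,8-tetramethyl-2-oxooctahydropyrano[3,2-b]pyran-4-yl acetate
Conditions: Ac2O, pyridine, DMAP (cat.), CH2Cl2, 0 °C to rt
Reagents that add atoms: acetic anhydride, CC(=O)OC(C)=O
Why: DMAP-catalysed acetylation of the only free (secondary) alcohol under conditions too mild for β-elimination from the lactone.

**Step 12**
Reactants: 17 (the acetate of step 11)
Product: 18 (3R,4S,4aS,6S,7R,8R,8aS)-7-hydroxy-3,4a,6,8-tetramethyl-2-oxooctahydropyrano[3,2-b]pyran-4-yl acetate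
Conditions: HF·pyridine, pyridine, THF, 0 °C to rt
Reagents that add atoms: none
Why: Fluoride cleavage of the silyl ether under buffered, non-basic conditions that leave the acetate and the lactone in place.

**Step 13**
Reactants: 19 methyl 2-[bis(2,2,2-trifluoroethoxy)phosphoryl]acetate
Product: 20 2-[bis(2,2,2-trifluoroethoxy)phosphoryl]acetic acid
Conditions: LiOH (1.0 equiv), THF/H2O, 0 °C; then aq. HCl
Reagents that add atoms: lithium hydroxide (hydroxide oxygen), [Li+].[OH-]
Why: Saponification of the carboxylic methyl ester with one equivalent of hydroxide at 0 °C, the carboxylate formed being protected against further attack.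

**Step 14**
Reactants: 18 (the C7 alcohol of step 12); 20 2-[bis(2,2,2-trifluoroethoxy)phosphoryl]acetic acid
Product: 21 (3R,4S,4aS,6S,7R,8R,8aS)-4-(acetyloxy)-3,4a,6,8-tetramethyl-2-oxooctahydropyrano[3,2-b]pyran-7-yl 2-[bis(2,2,2-trifluoroethoxy)phosphoryl]acetate
Conditions: EDC·HCl, DMAP (cat.), CH2Cl2, 0 °C to rt
Reagents that add atoms: none
Why: Steglich-type carbodiimide esterification of the equatorial secondary alcohol with retention at C7.

**Step 15**
Reactants: 22 octane-1,2-diol
Product: 23 2-oxooctanal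
Conditions: IBX (3 equiv), DMSO, rt; used at once
Reagents that add atoms: none
Why: IBX oxidises both hydroxyls of a 1,2-diol to the 1,2-dicarbonyl compound without cleaving the C–C bond.

**Step 16**
Reactants: 21 (the phosphonoacetate of step 14); 23 2-oxooctanal
Product: 24 Botcinin J, (3R,4S,4aS,6S,7R,8R,8aS)-4-(acetyloxy)-3,4a,6,8-tetramethyl-2-oxooctahydropyrano[3,2-b]pyran-7-yl (2Z)-4-oxodec-2-enoate
Conditions: KHMDS (1.0 equiv), 18-crown-6, THF, −78 °C; then 23, −78 °C; AcOH quench at −78 °C
Reagents that add atoms: none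
Why: Still–Gennari olefination: the electron-poor phosphonate anion (far more acidic than the lactone α-position) adds to the more electrophilic aldehyde carbonyl of the keto aldehyde and eliminates under kinetic control to the (Z)-enoate.

**Compound list**

1 | (S)-but-3-yn-2-ol | C[C@H](O)C#C | starting material
2 | methyl (S)-4-hydroxypent-2-ynoate | C[C@H](O)C#CC(=O)OC | intermediate
3 | methyl (4S)-4-methyl-3-oxooxetane-2-carboxylate (mixture at C2) | COC(=O)C1O[C@@H](C)C1=O | intermediate
4 | methyl (4S)-2,4-dimethyl-3-oxooxetane-2-carboxylate (mixture at C2) | COC(=O)C1(C)O[C@@H](C)C1=O | intermediate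
5 | methyl (4S)-3-hydroxy-2,4-dimethyloxetane-2-carboxylate (mixture at C2 and C3) | COC(=O)C1(C)O[C@@H](C)C1O | intermediate
6 | methyl (4S)-3-[(tert-butyldimethylsilyl)oxy]-2,4-dimethyloxetane-2-carboxylate (mixture at C2 and C3) | COC(=O)C1(C)O[C@@H](C)C1O[Si](C)(C)C(C)(C)C | intermediate
7 | allyloxytrimethylsilane | C=CCO[Si](C)(C)C | starting material
8 | (E)-trimethyl(prop-1-en-1-yloxy)silane | C/C=C/O[Si](C)(C)C | intermediate
9 | ring-opened zwitterion: ester enolate at C4, O-silyl oxocarbenium at C7 (metal-free drawing) | COC([O-])=C(C)O[C@@H](C)C=[O+][Si](C)(C)C(C)(C)C | intermediate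
10 | open-chain adduct: ester enolate at C4, O-trimethylsilyl oxocarbenium at C5 (metal-free drawing) | COC([O-])=C(C)O[C@@H](C)[C@H](O[Si](C)(C)C(C)(C)C)[C@@H](C)C=[O+][Si](C)(C)C | intermediate
11 | methyl (2S,3S,4R,5R,6S)-5-[(tert-butyldimethylsilyl)oxy]-2,4,6-trimethyl-3-[(trimethylsilyl)oxy]oxane-2-carboxylate | CC(C)(C)[Si](C)(C)O[C@@H]1[C@@H](C)[C@H](O[Si](C)(C)C)[C@@](C)(C(=O)OC)O[C@H]1C | intermediate
12 | (2S,3S,4R,5R,6S)-5-[(tert-butyldimethylsilyl)oxy]-2,4,6-trimethyl-3-[(trimethylsilyl)oxy]oxane-2-carbaldehyde | CC(C)(C)[Si](C)(C)O[C@@H]1[C@@H](C)[C@H](O[Si](C)(C)C)[C@@](C)(C=O)O[C@H]1C | intermediate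
13 | (4S)-4-benzyl-3-propanoyl-1,3-oxazolidin-2-one | CCC(=O)N1[C@@H](Cc2ccccc2)COC1=O | starting material
14 | (4S)-4-benzyl-3-[(2R,3S)-3-{(2S,3S,4R,5R,6S)-5-[(tert-butyldimethylsilyl)oxy]-2,4,6-trimethyl-3-[(trimethylsilyl)oxy]oxan-2-yl}-2-methyl-3-[(trimethylsilyl)oxy]propanoyl]-1,3-oxazolidin-2-one | CC(C)(C)[Si](C)(C)O[C@@H]1[C@@H](C)[C@H](O[Si](C)(C)C)[C@@](C)([C@@H](O[Si](C)(C)C)[C@@H](C)C(=O)N2[C@@H](Cc3ccccc3)COC2=O)O[C@H]1C | intermediate
15 | diol imide: compound 14 with both trimethylsilyl ethers cleaved to hydroxyls (TBS ether kept) | CC(C)(C)[Si](C)(C)O[C@@H]1[C@@H](C)[C@H](O)[C@@](C)([C@@H](O)[C@@H](C)C(=O)N2[C@@H](Cc3ccccc3)COC2=O)O[C@H]1C | intermediate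
16 | (3R,4S,4aR,6S,7R,8S,8aS)-7-[(tert-butyldimethylsilyl)oxy]-4-hydroxy-3,4a,6,8-tetramethylhexahydropyrano[3,2-b]pyran-2(3H)-one | CC(C)(C)[Si](C)(C)O[C@@H]1[C@@H](C)[C@@H]2OC(=O)[C@H](C)[C@H](O)[C@@]2(C)O[C@H]1C | intermediate
17 | (3R,4S,4aS,6S,7R,8S,8aS)-7-[(tert-butyldimethylsilyl)oxy]-3,4a,6,8-tetramethyl-2-oxooctahydropyrano[3,2-b]pyran-4-yl acetate | CC(C)(C)[Si](C)(C)O[C@@H]1[C@@H](C)[C@@H]2OC(=O)[C@H](C)[C@H](OC(C)=O)[C@@]2(C)O[C@H]1C | intermediate
18 | (3R,4S,4aS,6S,7R,8R,8aS)-7-hydroxy-3,4a,6,8-tetramethyl-2-oxooctahydropyrano[3,2-b]pyran-4-yl acetate | O[C@@H]1[C@@H](C)[C@@H]2OC(=O)[C@H](C)[C@H](OC(C)=O)[C@@]2(C)O[C@H]1C | intermediate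
19 | methyl 2-[bis(2,2,2-trifluoroethoxy)phosphoryl]acetate | COC(=O)CP(=O)(OCC(F)(F)F)OCC(F)(F)F | starting material
20 | 2-[bis(2,2,2-trifluoroethoxy)phosphoryl]acetic acid | OC(=O)CP(=O)(OCC(F)(F)F)OCC(F)(F)F | intermediate
21 | (3R,4S,4aS,6S,7R,8R,8aS)-4-(acetyloxy)-3,4a,6,8-tetramethyl-2-oxooctahydropyrano[3,2-b]pyran-7-yl 2-[bis(2,2,2-trifluoroethoxy)phosphoryl]acetate | FC(F)(F)COP(=O)(OCC(F)(F)F)CC(=O)O[C@@H]1[C@@H](C)[C@@H]2OC(=O)[C@H](C)[C@H](OC(C)=O)[C@@]2(C)O[C@H]1C | intermediate
22 | octane-1,2-diol | CCCCCCC(O)CO | starting material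
23 | 2-oxooctanal | CCCCCCC(=O)C=O | intermediate
24 | Botcinin J, (3R,4S,4aS,6S,7R,8R,8aS)-4-(acetyloxy)-3,4a,6,8-tetramethyl-2-oxooctahydropyrano[3,2-b]pyran-7-yl (2Z)-4-oxodec-2-enoate | CCCCCCC(=O)/C=C\C(=O)O[C@@H]1[C@@H](C)[C@@H]2OC(=O)[C@H](C)[C@H](OC(C)=O)[C@@]2(C)O[C@H]1C | target

**Totals**

Total step count: 16. Longest linear sequence: 13 steps (steps 1–5, 7–12, 14 and 16).

**Steps most likely to fail**

1. Step 7 (proposed new method). The zwitterion may be lost to cycloreversion into a pyruvate and an enol silane, to C–O ring opening of the oxetane or to oligomerisation, or the first C–C bond may form with poor facial selectivity. Fallback by known reactions, setting out from 5 and coming back at 11: a catalytic amount of Et3N in CH2Cl2 at 0 °C should open the strained aldol by retro-aldol cleavage to methyl 2-{[(2S)-1-oxopropan-2-yl]oxy}propanoate F1. Crotylboration with pinacol (Z)-crotylboronate (closed chair transition state, syn; Felkin–Anh, anti to the ether oxygen) should give methyl 2-{[(2S,3R,4S)-3-hydroxy-4-methylhex-5-en-2-yl]oxy}propanoate F2. TBSOTf and 2,6-lutidine give methyl 2-{[(2S,3R,4S)-3-[(tert-butyldimethylsilyl)oxy]-4-methylhex-5-en-2-yl]oxy}propanoate F3. Ozonolysis (O3, then PPh3) gives methyl 2-{[(2S,3R,4R)-3-[(tert-butyldimethylsilyl)oxy]-4-methyl-5-oxopentan-2-yl]oxy}propanoate F4. Soft enolisation of the α-alkoxy ester with TiCl4 and Bu3N at −78 °C and intramolecular aldol addition should close the ring to methyl (2S,3S,4S,5R,6S)-5-[(tert-butyldimethylsilyl)oxy]-3-hydroxy-2,4,6-trimethyloxane-2-carboxylate F5. Me3SiCl and imidazole then give 11.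

2. Step 9. The hindered neopentyl-type aldehyde may add sluggishly, the adduct may revert by retro-aldol cleavage, or the facial preferences of enolate and aldehyde may turn out mismatched.

3. Step 16. The γ-keto (Z)-enoate may isomerise to the (E)-isomer under the basic olefination conditions, acetate may be eliminated from the lactone, or the keto aldehyde may hydrate and oligomerise before it reacts. Fallback, setting out from 18 and ending at 24: the Z-alkene is brought in ready-made from maleic anhydride. Maleic anhydride and DMAP in CH2Cl2 give (2Z)-4-{[(3R,4S,4aS,6S,7R,8R,8aS)-4-(acetyloxy)-3,4a,6,8-tetramethyl-2-oxooctahydropyrano[3,2-b]pyran-7-yl]oxy}-4-oxobut-2-enoic acid F6. EtSH, EDC·HCl and DMAP give its S-ethyl thioester F7. Fukuyama coupling with n-C6H13ZnI and catalytic PdCl2(PPh3)2 in toluene at rt gives 24.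

Further compounds
F1 | step 7 | methyl 2-{[(2S)-1-oxopropan-2-yl]oxy}propanoate | COC(=O)C(C)O[C@@H](C)C=O
F2 | step 7 | methyl 2-{[(2S,3R,4S)-3-hydroxy-4-methylhex-5-en-2-yl]oxy}propanoate | COC(=O)C(C)O[C@@H](C)[C@H](O)[C@@H](C)C=C
F3 | step 7 | methyl 2-{[(2S,3R,4S)-3-[(tert-butyldimethylsilyl)oxy]-4-methylhex-5-en-2-yl]oxy}propanoate | COC(=O)C(C)O[C@@H](C)[C@H](O[Si](C)(C)C(C)(C)C)[C@@H](C)C=C
F4 | step 7 | methyl 2-{[(2S,3R,4R)-3-[(tert-butyldimethylsilyl)oxy]-4-methyl-5-oxopentan-2-yl]oxy}propanoate | COC(=O)C(C)O[C@@H](C)[C@H](O[Si](C)(C)C(C)(C)C)[C@@H](C)C=O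
F5 | step 7 | methyl (2S,3S,4S,5R,6S)-5-[(tert-butyldimethylsilyl)oxy]-3-hydroxy-2,4,6-trimethyloxane-2-carboxylate | CC(C)(C)[Si](C)(C)O[C@@H]1[C@@H](C)[C@H](O)[C@@](C)(C(=O)OC)O[C@H]1C
F6 | step 16 | (2Z)-4-{[(3R,4S,4aS,6S,7R,8R,8aS)-4-(acetyloxy)-3,4a,6,8-tetramethyl-2-oxooctahydropyrano[3,2-b]pyran-7-yl]oxy}-4-oxobut-2-enoic acid | OC(=O)/C=C\C(=O)O[C@@H]1[C@@H](C)[C@@H]2OC(=O)[C@H](C)[C@H](OC(C)=O)[C@@]2(C)O[C@H]1C
F7 | step 16 | (3R,4S,4aS,6S,7R,8R,8aS)-4-(acetyloxy)-3,4a,6,8-tetramethyl-2-oxooctahydropyrano[3,2-b]pyran-7-yl (2Z)-4-(ethylsulfanyl)-4-oxobut-2-enoate | CCSC(=O)/C=C\C(=O)O[C@@H]1[C@@H](C)[C@@H]2OC(=O)[C@H](C)[C@H](OC(C)=O)[C@@]2(C)O[C@H]1C
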